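The plan cuts ring C of the flavanone at C3–C4 and at the C2–H bond. C4 is an aryl ketone carbon on ring A, C3 an unsubstituted methylene and C2 an ether-bearing benzylic stereocentre, so ring C is the formal adduct of an aromatic formyl C–H bond across an aryl 1-phenylvinyl ether. A single rhodium-catalysed enantioselective endo hydroacylation forms C3–C4, closes ring C and sets C2 as S. Its precursor is a fully substituted benzaldehyde with the 1-phenylvinyloxy group ortho to the formyl group, the prenyl group beside it and both phenols flanking the methoxy group masked as MOM ethers; these are removed last.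

Key step: step 8

Remarks on the chemistry
- Flavanone numbering is used for 17 and 18: O1, C2, C3, C4, C4a, C5–C8, C8a; ring A is the benzo ring, ring B the phenyl group, ring C the pyranone. Prenyl = 3-methylbut-2-en-1-yl; MOM = methoxymethyl.
- Assumption: the target SMILES corresponds to 2S. In step 8, the DTBM-SEGPHOS antipode that gives 2S is to be fixed by a trial run.
- Design of the precursor 16:
  - The oxygen ortho to the formyl group on the side away from the vinyl ether (later O5) stays capped. A free phenol there would bind rhodium as a phenoxide chelate and hold the acyl metal away from the alkene.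
  - MOM is preferred to benzyl (hydrogenolysis would reduce the prenyl group) and to allyl (reactive towards rhodium hydride).
  - The ring carries no aryl C–H and the enol ether no allylic hydrogen, so cyclometalation and alkene isomerisation are excluded by construction.

Step 1
Reactants: 1 2-methoxyresorcinol; 2 chloromethyl methyl ether
Product: 3 1,3-bis(methoxymethoxy)-2-methoxybenzene
Conditions: NaH (2.4 equiv), MOMCl (2.4 equiv), DMF, 0 °C to rt
Reagents that add atoms: chloromethyl methyl ether, COCCl
Why: Williamson-type O-alkylation of both sodium phenoxides by the reactive α-chloro ether (MOM protection); the two hydroxyls are equivalent, so no selectivity is required.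

Step 2
Reactants: 3 1,3-bis(methoxymethoxy)-2-methoxybenzene; 4 bis(pinacolato)diboron
Product: 6 3,5-bis(methoxymethoxy)-4-methoxyphenol, via aryl pinacol boronate 5 (not isolated)
Conditions: [Ir(OMe)(cod)]2 (1.5 mol%), 4,4'-di-tert-butyl-2,2'-bipyridine (3 mol%), B2pin2, THF, 80 °C; then H2O2, aq. NaOH, 0 °C to rt
Reagents that add atoms: hydrogen peroxide, OO (phenol oxygen of 6); bis(pinacolato)diboron, CC1(C)OB(OC1(C)C)B1OC(C)(C)C(C)(C)O1 (boryl group of 5 only)
Why: Iridium-catalysed C–H borylation is sterically controlled and should select C5, the only C–H with no ortho substituent, and the boronate is oxidised in the same flask by basic peroxide (borylation–oxidation) without harm to the MOM acetals.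

Step 3
Reactants: 6 3,5-bis(methoxymethoxy)-4-methoxyphenol; 7 3-chloro-3-methylbut-1-yne
Product: 8 2-methoxy-1,3-bis(methoxymethoxy)-5-[(2-methylbut-3-yn-2-yl)oxy]benzene
Conditions: CuCl2·2H2O (1 mol%), DBU, MeCN, 0 °C
Reagents that add atoms: 3-chloro-3-methylbut-1-yne, C#CC(C)(C)Cl
Why: Copper-catalysed O-propargylation of a phenol with a tertiary propargylic chloride (through a copper-bound allenylidene-type electrophile) is the standard entry to aryl 1,1-dimethylpropargyl ethers and works best on electron-rich phenols.

Step 4
Reactants: 8 2-methoxy-1,3-bis(methoxymethoxy)-5-[(2-methylbut-3-yn-2-yl)oxy]benzene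
Product: 9 2-methoxy-1,3-bis(methoxymethoxy)-5-[(2-methylbut-3-en-2-yl)oxy]benzene
Conditions: H2 (1 atm), Pd/CaCO3 poisoned with Pb(OAc)2, quinoline, EtOAc, rt
Reagents that add atoms: none
Why: Lindlar semihydrogenation should stop at the terminal alkene on the poisoned palladium surface, and aryl MOM ethers are inert to it.

Step 5
Reactants: 9 2-methoxy-1,3-bis(methoxymethoxy)-5-[(2-methylbut-3-en-2-yl)oxy]benzene
Product: 11 4-methoxy-3,5-bis(methoxymethoxy)-2-(3-methylbut-2-en-1-yl)phenol, via ortho-dienone 10 (not isolated)
Conditions: PhNEt2, 130 °C, argon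
Reagents that add atoms: none
Why: Aromatic Claisen rearrangement ([3,3]-sigmatropic shift) transfers the 1,1-dimethylallyl group with allylic inversion, hence as a linear prenyl group, to one of the two equivalent ortho carbons (the para position is blocked by methoxy), and the dienone tautomerises to the phenol.

Step 6
Reactants: 11 4-methoxy-3,5-bis(methoxymethoxy)-2-(3-methylbut-2-en-1-yl)phenol; 12 formaldehyde (used as paraformaldehyde)
Product: 14 2-hydroxy-5-methoxy-4,6-bis(methoxymethoxy)-3-(3-methylbut-2-en-1-yl)benzaldehyde, via salicyl alcohol 13 (not isolated)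
Conditions: MgCl2 (anhydrous), Et3N, (CH2O)n, MeCN, reflux
Reagents that add atoms: formaldehyde (as paraformaldehyde), C=O
Why: Magnesium phenoxide-directed ortho-formylation (Casnati–Skattebøl reaction) hydroxymethylates the only free ring position, which lies ortho to the hydroxyl, and hydride transfer to a second formaldehyde gives the aldehyde under basic conditions that spare MOM ethers and the prenyl alkene.

Step 7
Reactants: 14 2-hydroxy-5-methoxy-4,6-bis(methoxymethoxy)-3-(3-methylbut-2-en-1-yl)benzaldehyde; 15 1-phenylvinylboronic acid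
Product: 16 5-methoxy-4,6-bis(methoxymethoxy)-3-(3-methylbut-2-en-1-yl)-2-[(1-phenylethenyl)oxy]benzaldehyde
Conditions: Cu(OAc)2 (2 equiv), pyridine, 1-phenylvinylboronic acid (2.5 equiv), 4 Å molecular sieves, CH2Cl2, dry air, rt; chromatography on Et3N-washed silica
Reagents that add atoms: 1-phenylvinylboronic acid, C=C(B(O)O)c1ccccc1
Why: Chan–Lam oxidative C–O coupling, in which the copper phenoxide transmetalates with the alkenylboronic acid and reductive elimination from trivalent copper should give the aryl alkenyl ether under mild basic conditions that leave the aldehyde, the MOM ethers and the prenyl group untouched; excess boronic acid offsets protodeboronation.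

Step 8
Reactants: 16 5-methoxy-4,6-bis(methoxymethoxy)-3-(3-methylbut-2-en-1-yl)-2-[(1-phenylethenyl)oxy]benzaldehyde
Product: 17 (2S)-6-methoxy-5,7-bis(methoxymethoxy)-8-(3-methylbut-2-en-1-yl)-2-phenyl-2,3-dihydro-4H-chromen-4-one (agrandol 5,7-bis-MOM ether)
Conditions: [Rh(cod)Cl]2 (2.5 mol%), DTBM-SEGPHOS (5 mol%, the enantiomer that delivers (2S)-17), NaB[3,5-(CF3)2C6H3]4 (5 mol%), dry THF, 25 to 60 °C, argon
Reagents that add atoms: none
Why: Proposed new method: the cationic bisphosphine complex of monovalent rhodium, formed from [Rh(cod)Cl]2, the ligand and the sodium borate, should add oxidatively to the formyl C–H bond of 16, bind the tethered 1-phenylvinyl ether, transfer hydride to the oxygen- and phenyl-bearing alkene carbon (C2) while rhodium takes the terminal CH2 (C3), and then eliminate reductively from the seven-membered acyl alkyl complex of trivalent rhodium to form C3–C4. The closest known reaction type is the rhodium-catalysed enantioselective endo hydroacylation of ortho-allylbenzaldehydes bearing 1,1-disubstituted alkenes to 3-substituted tetralones, of which 16 is the oxygen-tethered analogue; an aryl enol ether has not been shown as the alkene partner. Ring C closes in a formal 6-endo-trig mode. C2 is set in the hydride transfer under control of the chiral bisphosphine, which must direct hydride to the Re face of C2 (O1, phenyl ipso carbon and C3 clockwise) to give 2S. The step needs endo over exo regiochemistry, secured by the 1,1-disubstituted alkene (the exo path would require a tertiary alkylrhodium and a quaternary centre) and by the enol ether polarity, and chemoselectivity over the prenyl alkene, which is trisubstituted and sits meta to the acyl carbon. The enol ether has no allylic hydrogen, so alkene isomerisation cannot compete, and the MOM cap on the oxygen ortho to the formyl group prevents a phenoxide chelate that would hold rhodium away from the alkene.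

Step 9
Reactants: 17 (2S)-6-methoxy-5,7-bis(methoxymethoxy)-8-(3-methylbut-2-en-1-yl)-2-phenyl-2,3-dihydro-4H-chromen-4-one
Product: 18 agrandol, (2S)-5,7-dihydroxy-6-methoxy-8-(3-methylbut-2-en-1-yl)-2-phenyl-2,3-dihydro-4H-chromen-4-one
Conditions: dilute HCl (about 1 M), MeOH, 25 to 40 °C
Reagents that add atoms: none
Why: Acid-catalysed acetal solvolysis (MOM cleavage) in methanol should outpace protonation of the trisubstituted prenyl alkene at low acid strength, and acid, unlike base, does not open the flavanone by retro-oxa-Michael reaction, so C2 should be retained.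

Compound list
1 | 2-methoxyresorcinol (2-methoxybenzene-1,3-diol) | COc1c(O)cccc1O | starting material
2 | chloromethyl methyl ether | COCCl | starting material
3 | 1,3-bis(methoxymethoxy)-2-methoxybenzene | COCOc1cccc(OCOC)c1OC | intermediate
4 | bis(pinacolato)diboron | CC1(C)OB(OC1(C)C)B1OC(C)(C)C(C)(C)O1 | starting material
5 | 2-[3,5-bis(methoxymethoxy)-4-methoxyphenyl]-4,4,5,5-tetramethyl-1,3,2-dioxaborolane | COCOc1cc(B2OC(C)(C)C(C)(C)O2)cc(OCOC)c1OC | intermediate
6 | 3,5-bis(methoxymethoxy)-4-methoxyphenol | COCOc1cc(O)cc(OCOC)c1OC | intermediate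
7 | 3-chloro-3-methylbut-1-yne | C#CC(C)(C)Cl | starting material
8 | 2-methoxy-1,3-bis(methoxymethoxy)-5-[(2-methylbut-3-yn-2-yl)oxy]benzene | COCOc1cc(OC(C)(C)C#C)cc(OCOC)c1OC | intermediate
9 | 2-methoxy-1,3-bis(methoxymethoxy)-5-[(2-methylbut-3-en-2-yl)oxy]benzene | COCOc1cc(OC(C)(C)C=C)cc(OCOC)c1OC | intermediate
10 | 4-methoxy-3,5-bis(methoxymethoxy)-6-(3-methylbut-2-en-1-yl)cyclohexa-2,4-dien-1-one (racemic) | O=C1C=C(OCOC)C(OC)=C(OCOC)C1CC=C(C)C | intermediate
11 | 4-methoxy-3,5-bis(methoxymethoxy)-2-(3-methylbut-2-en-1-yl)phenol | COCOc1cc(O)c(CC=C(C)C)c(OCOC)c1OC | intermediate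
12 | formaldehyde (used as paraformaldehyde) | C=O | starting material
13 | 2-(hydroxymethyl)-4-methoxy-3,5-bis(methoxymethoxy)-6-(3-methylbut-2-en-1-yl)phenol | OCc1c(O)c(CC=C(C)C)c(OCOC)c(OC)c1OCOC | intermediate
14 | 2-hydroxy-5-methoxy-4,6-bis(methoxymethoxy)-3-(3-methylbut-2-en-1-yl)benzaldehyde | O=Cc1c(O)c(CC=C(C)C)c(OCOC)c(OC)c1OCOC | intermediate
15 | 1-phenylvinylboronic acid | C=C(B(O)O)c1ccccc1 | starting material
16 | 5-methoxy-4,6-bis(methoxymethoxy)-3-(3-methylbut-2-en-1-yl)-2-[(1-phenylethenyl)oxy]benzaldehyde | O=Cc1c(OC(=C)c2ccccc2)c(CC=C(C)C)c(OCOC)c(OC)c1OCOC | intermediate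
17 | (2S)-6-methoxy-5,7-bis(methoxymethoxy)-8-(3-methylbut-2-en-1-yl)-2-phenyl-2,3-dihydro-4H-chromen-4-one | COCOc1c(OC)c(OCOC)c(CC=C(C)C)c2c1C(=O)C[C@@H](c1ccccc1)O2 | intermediate
18 | agrandol, (2S)-5,7-dihydroxy-6-methoxy-8-(3-methylbut-2-en-1-yl)-2-phenyl-2,3-dihydro-4H-chromen-4-one | COc1c(O)c(CC=C(C)C)c2c(c1O)C(=O)C[C@@H](c1ccccc1)O2 | target

Total step count: 9. Longest linear sequence: 9 steps (1 to 18).

Steps most likely to fail

1. Step 8 (hydroacylation).
   - What may go wrong: the acyl rhodium hydride may decarbonylate; the Lewis-acidic cation may trigger Prins-type addition of the enol ether to the aldehyde; hydride insertion may go the exo way; facial selectivity in the hydride transfer may be poor.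
   - Fallback (known chemistry), setting out from 14: addition of HC≡CMgBr (3 equiv, THF, 0 °C) should give the propargylic alcohol 2-(1-hydroxyprop-2-yn-1-yl)-4-methoxy-3,5-bis(methoxymethoxy)-6-(3-methylbut-2-en-1-yl)phenol F1. Oxidation with MnO2 in CH2Cl2 should give the ethynyl ketone 1-[2-hydroxy-5-methoxy-4,6-bis(methoxymethoxy)-3-(3-methylbut-2-en-1-yl)phenyl]prop-2-yn-1-one F2. K2CO3 in acetone (6-endo-dig oxa-Michael addition) should close it to the chromone 6-methoxy-5,7-bis(methoxymethoxy)-8-(3-methylbut-2-en-1-yl)-4H-chromen-4-one F3. Asymmetric conjugate addition of phenylboronic acid with Pd(OCOCF3)2 and a chiral pyridine–oxazoline ligand (t-BuPyOx, antipode chosen for 2S; NH4PF6, H2O, ClCH2CH2Cl, 60 °C) comes back to the route at 17.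

2. Step 7 (O-vinylation).
   - What may go wrong: C–O coupling may be slow at a phenol that is flanked by two ortho substituents and hydrogen-bonded to the formyl group; the α-substituted alkenylboronic acid may protodeboronate; the enol ether may hydrolyse during isolation.
   - Fallback, setting out from 14: Mitsunobu etherification with racemic 2-bromo-1-phenylethanol (PPh3, DIAD, THF, 0 °C to rt) should give the bromo ether 2-(2-bromo-1-phenylethoxy)-5-methoxy-4,6-bis(methoxymethoxy)-3-(3-methylbut-2-en-1-yl)benzaldehyde F4. E2 dehydrobromination with KOtBu in THF at 0 °C, for which only the benzylic hydrogen is available, comes back to the route at 16.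

3. Step 9 (deprotection).
   - What may go wrong: the freed 7-hydroxyl may add to the prenyl alkene under acid (chroman formation); acid-mediated opening and reclosure of ring C may erode C2.
   - Fallback, setting out from 17: acetal-to-silyl exchange under buffered aprotic conditions (Me3SiOSO2CF3, 2,2'-bipyridyl, CH2Cl2, 0 °C) should give the bis-silyl ether (2S)-6-methoxy-8-(3-methylbut-2-en-1-yl)-2-phenyl-5,7-bis[(trimethylsilyl)oxy]-2,3-dihydro-4H-chromen-4-one F5. Hydrolysis with water at neutral pH comes back to the route at 18.

Further compounds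
F1 | step 8 | 2-(1-hydroxyprop-2-yn-1-yl)-4-methoxy-3,5-bis(methoxymethoxy)-6-(3-methylbut-2-en-1-yl)phenol (racemic) | C#CC(O)c1c(O)c(CC=C(C)C)c(OCOC)c(OC)c1OCOC
F2 | step 8 | 1-[2-hydroxy-5-methoxy-4,6-bis(methoxymethoxy)-3-(3-methylbut-2-en-1-yl)phenyl]prop-2-yn-1-one | C#CC(=O)c1c(O)c(CC=C(C)C)c(OCOC)c(OC)c1OCOC
F3 | step 8 | 6-methoxy-5,7-bis(methoxymethoxy)-8-(3-methylbut-2-en-1-yl)-4H-chromen-4-one | O=c1ccoc2c(CC=C(C)C)c(OCOC)c(OC)c(OCOC)c12
F4 | step 7 | 2-(2-bromo-1-phenylethoxy)-5-methoxy-4,6-bis(methoxymethoxy)-3-(3-methylbut-2-en-1-yl)benzaldehyde (racemic) | O=Cc1c(OC(CBr)c2ccccc2)c(CC=C(C)C)c(OCOC)c(OC)c1OCOC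
F5 | step 9 | (2S)-6-methoxy-8-(3-methylbut-2-en-1-yl)-2-phenyl-5,7-bis[(trimethylsilyl)oxy]-2,3-dihydro-4H-chromen-4-one | COc1c(O[Si](C)(C)C)c(CC=C(C)C)c2c(c1O[Si](C)(C)C)C(=O)C[C@@H](c1ccccc1)O2
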